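**Retrosynthetic overview**
- The target comes from global deprotection of its hexadeca-O-(4-methylbenzyl), mono-O-silyl ether. The C8–C1 bond between the flavan and the chalcane half is made by ring expansion of a trans-epoxide with a galloyl cation to a 1,3-dioxolan-2-ylium ion, which C8 of the protected epigallocatechin gallate opens; this also installs the upper gallate and sets the diarylmethine centre.
- The protected epigallocatechin gallate comes from the same epoxide: acylative opening with the galloyl chloride (chloride anti at the benzylic carbon), then phenoxide SN2 closure of ring C (2,3-cis).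
- The epoxide comes from Shi epoxidation of an (E)-1,3-diarylpropene, made by Friedel–Crafts allylation of a ring-A phenol with a 1-arylallyl alcohol (ring-B aryl Grignard reagent plus acrolein).
- All six trioxygenated rings come from resorcinol: ring A by C–H borylation/oxidation, the pyrogallol rings (ring B, galloyl) by ortho-lithiation/borate oxidation; the carboxyl carbons come from CO2.
- Ring order: aromatic rings, then the oxirane, then ring C of the lower unit, then the transient dioxolanylium ring in the coupling; the upper half stays acyclic.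

Abbreviations: MBn = 4-methylbenzyl (4-MeC6H4CH2), MBnO = (4-methylbenzyl)oxy, TBS = tert-butyldimethylsilyl, TBSO = its ether.

Assumption: 4-methylbenzyl bromide and TBSCl are protecting-group reagents and CO2 is a one-carbon starting material; 4-methylbenzyl replaces benzyl because every C–H of its ring has an ortho substituent, so the borylation in step 2 should touch only ring A.

**Step 1**
Reactants: 1 resorcinol
Product: 2 1,3-bis(MBnO)benzene
Conditions: 4-MeC6H4CH2Br (2.2 equiv), K2CO3, DMF, 60 °C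
Reagents that add atoms: 4-methylbenzyl bromide, Cc1ccc(CBr)cc1
Why: Double Williamson etherification of the two phenols; no stereocentre is involved.

**Step 2**
Reactants: 2 1,3-bis(MBnO)benzene
Product: 4 3,5-bis(MBnO)phenol, via arylboronic pinacol ester 3 (not isolated)
Conditions: [Ir(OMe)(cod)]2 (1.5 mol%), 4,4'-di-tert-butyl-2,2'-bipyridine (3 mol%), B2pin2 (0.7 equiv), THF, 80 °C; then KHSO5 (Oxone), acetone/H2O, rt
Reagents that add atoms: bis(pinacolato)diboron, CC1(C)OB(OC1(C)C)B1OC(C)(C)C(C)(C)O1 (boron only in 3); potassium peroxymonosulfate, [K+].[O-]S(=O)(=O)OO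
Why: Sterically controlled iridium-catalysed C–H borylation takes the only arene C–H without an ortho substituent (C5), and oxidation of the boronate in the same flask (aryl shift from boron to oxygen) gives the phloroglucinol pattern.

**Step 3**
Reactants: 2 1,3-bis(MBnO)benzene
Product: 7 2,6-bis(MBnO)phenol, via aryllithium 5 (not isolated), via dimethyl arylboronate 6 (not isolated)
Conditions: n-BuLi, THF, 0 °C; B(OMe)3, −78 °C → rt; H2O2 (30% aq), 0 °C → rt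
Reagents that add atoms: n-butyllithium, [Li]CCCC (Li only in 5); trimethyl borate, COB(OC)OC (boron only in 6); hydrogen peroxide, OO
Why: Directed ortho-lithiation between the two alkoxy groups, borylation and oxidative aryl migration from boron to oxygen give the pyrogallol pattern.

**Step 4**
Reactants: 7 2,6-bis(MBnO)phenol
Product: 8 4-bromo-2,6-bis(MBnO)phenol
Conditions: NBS (1.0 equiv), MeCN, −20 °C, dark
Reagents that add atoms: N-bromosuccinimide, O=C1CCC(=O)N1Br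
Why: Electrophilic aromatic bromination goes para to the free phenol because both ortho positions are blocked.

**Step 5**
Reactants: 8 4-bromo-2,6-bis(MBnO)phenol
Product: 9 5-bromo-1,2,3-tris(MBnO)benzene
Conditions: 4-MeC6H4CH2Br, K2CO3, DMF, 50 °C
Reagents that add atoms: 4-methylbenzyl bromide, Cc1ccc(CBr)cc1
Why: Williamson etherification of the remaining phenol.

**Step 6**
Reactants: 9 5-bromo-1,2,3-tris(MBnO)benzene; 10 carbon dioxide
Product: 13 3,4,5-tris(MBnO)benzoyl chloride, via aryllithium 11 (not isolated), via lithium carboxylate 12 (not isolated)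
Conditions: n-BuLi, THF, −78 °C; CO2; evaporate; (COCl)2, DMF (cat.), CH2Cl2, 0 °C → rt
Reagents that add atoms: n-butyllithium, [Li]CCCC (Li only in 11 and 12); oxalyl chloride, ClC(=O)C(Cl)=O
Why: Bromine–lithium exchange, carboxylation of the aryllithium and conversion of the carboxylate into the acid chloride with oxalyl chloride.

**Step 7**
Reactants: 9 5-bromo-1,2,3-tris(MBnO)benzene; 14 acrolein
Product: 17 racemic 1-[3,4,5-tris(MBnO)phenyl]prop-2-en-1-ol, via arylmagnesium bromide 15 (not isolated), via bromomagnesium alkoxide 16 (not isolated)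
Conditions: Mg turnings (I2 cat.), THF, 50 °C; 14, −78 → −20 °C; aq. NH4Cl
Reagents that add atoms: magnesium, [Mg] (Mg only in 15 and 16)
Why: Magnesium insertion into the aryl C–Br bond gives the Grignard reagent, and Grignard 1,2-addition to the enal gives the allylic alcohol; the carbinol centre is racemic and is erased in step 8.

**Step 8**
Reactants: 17 racemic 1-[3,4,5-tris(MBnO)phenyl]prop-2-en-1-ol; 4 3,5-bis(MBnO)phenol
Product: 18 3,5-bis(MBnO)-2-[(2E)-3-[3,4,5-tris(MBnO)phenyl]prop-2-en-1-yl]phenol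
Conditions: H2SO4 on SiO2 (cat.), 4 (2 equiv), CH2Cl2, rt
Reagents that add atoms: none
Why: Acid-catalysed Friedel–Crafts allylation: the aryl-stabilised allyl cation is attacked at its terminus by C2 of the phenol (ortho to OH, the less hindered activated position), giving the conjugated E-alkene.

**Step 9**
Reactants: 18 the (E)-alkene phenol
Product: 19 tert-butyldimethylsilyl ether of 18
Conditions: TBSCl, imidazole, DMF, rt
Reagents that add atoms: tert-butyldimethylsilyl chloride, CC(C)(C)[Si](C)(C)Cl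
Why: Silylation masks the phenol against Oxone and against premature attack on the epoxide.

**Step 10**
Reactants: 19 the silyl-protected (E)-alkene
Product: 20 (2R,3R)-2-[2-(TBSO)-4,6-bis(MBnO)benzyl]-3-[3,4,5-tris(MBnO)phenyl]oxirane
Conditions: D-fructose-derived Shi ketone (30 mol%), KHSO5 (Oxone), K2CO3, Bu4NHSO4, MeCN/CH2(OMe)2/aq. Na2B4O7 buffer (pH 10.5), 0 °C
Reagents that add atoms: potassium peroxymonosulfate, [K+].[O-]S(=O)(=O)OO
Why: Shi asymmetric epoxidation: the chiral dioxirane attacks the trans-alkene through the spiro transition state and gives the (R,R)-epoxide, which sets the oxygen-bearing carbon of both halves (C3 of the flavan, C2 of the chalcane chain).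

**Step 11**
Reactants: 20 the (2R,3R)-epoxide; 13 3,4,5-tris(MBnO)benzoyl chloride
Product: 21 (1S,2R)-1-chloro-3-[2-(TBSO)-4,6-bis(MBnO)phenyl]-1-[3,4,5-tris(MBnO)phenyl]propan-2-yl 3,4,5-tris(MBnO)benzoate
Conditions: Bu4NCl (10 mol%), CH2Cl2, 0 °C → rt
Reagents that add atoms: none
Why: Acylative opening of the epoxide by the acid chloride: the epoxide oxygen is acylated and stays on the (R) carbon, while chloride enters at the benzylic carbon with inversion to give the anti chloro ester.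

**Step 12**
Reactants: 21 the anti chloro ester
Product: 23 (2R,3R)-5,7-bis(MBnO)-2-[3,4,5-tris(MBnO)phenyl]-3,4-dihydro-2H-chromen-3-yl 3,4,5-tris(MBnO)benzoate, via tetrabutylammonium phenoxide 22 (not isolated)
Conditions: Bu4NF (1.05 equiv), THF, −40 → 0 °C
Reagents that add atoms: tetrabutylammonium fluoride, CCCC[N+](CCCC)(CCCC)CCCC.[F-] (cation only in 22)
Why: Fluoride removes the silyl group and the phenoxide displaces the benzylic chloride by 6-exo-tet SN2 (intramolecular Williamson etherification) with inversion, so the double inversion from the epoxide gives the 2,3-cis (2R,3R) ring C.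

**Step 13**
Reactants: 20 the (2R,3R)-epoxide; 13 3,4,5-tris(MBnO)benzoyl chloride; 23 the protected epigallocatechin gallate
Product: 26 (1R,2R)-1-{(2R,3R)-5,7-bis(MBnO)-3-{[3,4,5-tris(MBnO)benzoyl]oxy}-2-[3,4,5-tris(MBnO)phenyl]-3,4-dihydro-2H-chromen-8-yl}-3-[2-(TBSO)-4,6-bis(MBnO)phenyl]-1-[3,4,5-tris(MBnO)phenyl]propan-2-yl 3,4,5-tris(MBnO)benzoate, via aroyl triflate 24 (not isolated), via dioxolanylium triflate 25 (not isolated)
Conditions: 13 (1.2 equiv), AgOSO2CF3 (1.2 equiv), 2,6-di-tert-butyl-4-methylpyridine, 4 Å MS, CH2Cl2, −78 °C; 20; then 23 (3 equiv), −78 → −30 °C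
Reagents that add atoms: silver trifluoromethanesulfonate, [Ag+].[O-]S(=O)(=O)C(F)(F)F (triflate only in 24 and 25)
Why: Proposed new method: the aroyl triflate O-acylates the oxirane, its benzylic C–O bond ionises while the ester carbonyl oxygen closes on the same face, so the three-membered ring is expanded (cationic, not pericyclic) to the trans-4,5-disubstituted 2-aryl-1,3-dioxolan-2-ylium ion 25, and C8 of 23 (the preferred nucleophilic site of ring A in benzyl-type protected flavan-3-ols) opens this ion at its benzylic carbon anti to the ring oxygen in a Friedel–Crafts alkylation with inversion, which forms the C8–C1 bond, sets the (1R) diarylmethine anti to the (2R) ester and leaves the galloyl ester in place; the closest known reaction types are acylative epoxide opening through acyloxonium ions, acyloxonium-directed 1,2-trans Friedel–Crafts C-glycosylation and 3-O-acyl-directed 4→8 flavan couplings.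

**Step 14**
Reactants: 26 the protected dimer
Product: 28 CNP0155034.2 (target), via desilylated phenol 27 (not isolated)
Conditions: KHF2, MeOH/THF, rt; then H2 (1 atm), Pd(OH)2/C, THF/MeOH, rt
Reagents that add atoms: none
Why: Fluoride cleaves the aryl silyl ether and hydrogenolysis removes the sixteen 4-methylbenzyl ethers without touching a stereocentre.

**Compound list**
1 | resorcinol | Oc1cccc(O)c1 | starting material
2 | 1,3-bis[(4-methylbenzyl)oxy]benzene | c1c(OCc5ccc(C)cc5)cccc1OCc5ccc(C)cc5 | intermediate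
3 | 2-{3,5-bis[(4-methylbenzyl)oxy]phenyl}-4,4,5,5-tetramethyl-1,3,2-dioxaborolane | c1c(OCc5ccc(C)cc5)cc(B3OC(C)(C)C(C)(C)O3)cc1OCc5ccc(C)cc5 | intermediate
4 | 3,5-bis[(4-methylbenzyl)oxy]phenol | Oc1cc(OCc5ccc(C)cc5)cc(OCc5ccc(C)cc5)c1 | intermediate
5 | {2,6-bis[(4-methylbenzyl)oxy]phenyl}lithium | [Li]c1c(OCc5ccc(C)cc5)cccc1OCc5ccc(C)cc5 | intermediate
6 | dimethyl {2,6-bis[(4-methylbenzyl)oxy]phenyl}boronate | COB(OC)c1c(OCc5ccc(C)cc5)cccc1OCc5ccc(C)cc5 | intermediate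
7 | 2,6-bis[(4-methylbenzyl)oxy]phenol | Oc1c(OCc5ccc(C)cc5)cccc1OCc5ccc(C)cc5 | intermediate
8 | 4-bromo-2,6-bis[(4-methylbenzyl)oxy]phenol | Oc1c(OCc5ccc(C)cc5)cc(Br)cc1OCc5ccc(C)cc5 | intermediate
9 | 5-bromo-1,2,3-tris[(4-methylbenzyl)oxy]benzene | Brc1cc(OCc5ccc(C)cc5)c(OCc5ccc(C)cc5)c(OCc5ccc(C)cc5)c1 | intermediate
10 | carbon dioxide | O=C=O | starting material
11 | {3,4,5-tris[(4-methylbenzyl)oxy]phenyl}lithium | [Li]c1cc(OCc5ccc(C)cc5)c(OCc5ccc(C)cc5)c(OCc5ccc(C)cc5)c1 | intermediate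
12 | lithium 3,4,5-tris[(4-methylbenzyl)oxy]benzoate | [Li+].[O-]C(=O)c1cc(OCc5ccc(C)cc5)c(OCc5ccc(C)cc5)c(OCc5ccc(C)cc5)c1 | intermediate
13 | 3,4,5-tris[(4-methylbenzyl)oxy]benzoyl chloride | ClC(=O)c1cc(OCc5ccc(C)cc5)c(OCc5ccc(C)cc5)c(OCc5ccc(C)cc5)c1 | intermediate
14 | acrolein (prop-2-enal) | C=CC=O | starting material
15 | {3,4,5-tris[(4-methylbenzyl)oxy]phenyl}magnesium bromide | Br[Mg]c1cc(OCc5ccc(C)cc5)c(OCc5ccc(C)cc5)c(OCc5ccc(C)cc5)c1 | intermediate
16 | bromomagnesium 1-{3,4,5-tris[(4-methylbenzyl)oxy]phenyl}prop-2-en-1-olate (racemic) | Br[Mg]OC(C=C)c1cc(OCc5ccc(C)cc5)c(OCc5ccc(C)cc5)c(OCc5ccc(C)cc5)c1 | intermediate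
17 | 1-{3,4,5-tris[(4-methylbenzyl)oxy]phenyl}prop-2-en-1-ol (racemic) | OC(C=C)c1cc(OCc5ccc(C)cc5)c(OCc5ccc(C)cc5)c(OCc5ccc(C)cc5)c1 | intermediate
18 | 3,5-bis(MBnO)-2-[(2E)-3-[3,4,5-tris(MBnO)phenyl]prop-2-en-1-yl]phenol | Oc1cc(OCc5ccc(C)cc5)cc(OCc5ccc(C)cc5)c1C/C=C/c4cc(OCc5ccc(C)cc5)c(OCc5ccc(C)cc5)c(OCc5ccc(C)cc5)c4 | intermediate
19 | tert-butyl{3,5-bis(MBnO)-2-[(2E)-3-[3,4,5-tris(MBnO)phenyl]prop-2-en-1-yl]phenoxy}dimethylsilane | CC(C)(C)[Si](C)(C)Oc1cc(OCc5ccc(C)cc5)cc(OCc5ccc(C)cc5)c1C/C=C/c4cc(OCc5ccc(C)cc5)c(OCc5ccc(C)cc5)c(OCc5ccc(C)cc5)c4 | intermediate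
20 | (2R,3R)-2-[2-(TBSO)-4,6-bis(MBnO)benzyl]-3-[3,4,5-tris(MBnO)phenyl]oxirane (trans) | CC(C)(C)[Si](C)(C)Oc1cc(OCc5ccc(C)cc5)cc(OCc5ccc(C)cc5)c1C[C@H]3O[C@@H]3c4cc(OCc5ccc(C)cc5)c(OCc5ccc(C)cc5)c(OCc5ccc(C)cc5)c4 | intermediate
21 | (1S,2R)-1-chloro-3-[2-(TBSO)-4,6-bis(MBnO)phenyl]-1-[3,4,5-tris(MBnO)phenyl]propan-2-yl 3,4,5-tris(MBnO)benzoate | CC(C)(C)[Si](C)(C)Oc1cc(OCc5ccc(C)cc5)cc(OCc5ccc(C)cc5)c1C[C@@H](OC(=O)c6cc(OCc5ccc(C)cc5)c(OCc5ccc(C)cc5)c(OCc5ccc(C)cc5)c6)[C@@H](Cl)c4cc(OCc5ccc(C)cc5)c(OCc5ccc(C)cc5)c(OCc5ccc(C)cc5)c4 | intermediate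
22 | tetrabutylammonium 3,5-bis(MBnO)-2-[(2R,3S)-3-chloro-2-{[3,4,5-tris(MBnO)benzoyl]oxy}-3-[3,4,5-tris(MBnO)phenyl]propyl]phenoxide | CCCC[N+](CCCC)(CCCC)CCCC.[O-]c1cc(OCc5ccc(C)cc5)cc(OCc5ccc(C)cc5)c1C[C@@H](OC(=O)c6cc(OCc5ccc(C)cc5)c(OCc5ccc(C)cc5)c(OCc5ccc(C)cc5)c6)[C@@H](Cl)c4cc(OCc5ccc(C)cc5)c(OCc5ccc(C)cc5)c(OCc5ccc(C)cc5)c4 | intermediate
23 | (2R,3R)-5,7-bis(MBnO)-2-[3,4,5-tris(MBnO)phenyl]-3,4-dihydro-2H-chromen-3-yl 3,4,5-tris(MBnO)benzoate | c1c(OCc5ccc(C)cc5)cc(OCc5ccc(C)cc5)c2c1O[C@H](c4cc(OCc5ccc(C)cc5)c(OCc5ccc(C)cc5)c(OCc5ccc(C)cc5)c4)[C@H](OC(=O)c6cc(OCc5ccc(C)cc5)c(OCc5ccc(C)cc5)c(OCc5ccc(C)cc5)c6)C2 | intermediate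
24 | 3,4,5-tris(MBnO)benzoyl trifluoromethanesulfonate | O=C(OS(=O)(=O)C(F)(F)F)c1cc(OCc5ccc(C)cc5)c(OCc5ccc(C)cc5)c(OCc5ccc(C)cc5)c1 | intermediate
25 | (4R,5R)-4-[2-(TBSO)-4,6-bis(MBnO)benzyl]-2,5-bis[3,4,5-tris(MBnO)phenyl]-1,3-dioxolan-2-ylium trifluoromethanesulfonate (4,5-trans) | CC(C)(C)[Si](C)(C)Oc1cc(OCc5ccc(C)cc5)cc(OCc5ccc(C)cc5)c1C[C@H]3OC(c6cc(OCc5ccc(C)cc5)c(OCc5ccc(C)cc5)c(OCc5ccc(C)cc5)c6)=[O+][C@@H]3c4cc(OCc5ccc(C)cc5)c(OCc5ccc(C)cc5)c(OCc5ccc(C)cc5)c4.[O-]S(=O)(=O)C(F)(F)F | intermediate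
26 | (1R,2R)-1-{(2R,3R)-5,7-bis(MBnO)-3-{[3,4,5-tris(MBnO)benzoyl]oxy}-2-[3,4,5-tris(MBnO)phenyl]-3,4-dihydro-2H-chromen-8-yl}-3-[2-(TBSO)-4,6-bis(MBnO)phenyl]-1-[3,4,5-tris(MBnO)phenyl]propan-2-yl 3,4,5-tris(MBnO)benzoate | O=C(O[C@H](Cc1c(O[Si](C)(C)C(C)(C)C)cc(OCc5ccc(C)cc5)cc1OCc5ccc(C)cc5)[C@H](c1cc(OCc5ccc(C)cc5)c(OCc5ccc(C)cc5)c(OCc5ccc(C)cc5)c1)c1c(OCc5ccc(C)cc5)cc(OCc5ccc(C)cc5)c2c1O[C@H](c1cc(OCc5ccc(C)cc5)c(OCc5ccc(C)cc5)c(OCc5ccc(C)cc5)c1)[C@H](OC(=O)c1cc(OCc5ccc(C)cc5)c(OCc5ccc(C)cc5)c(OCc5ccc(C)cc5)c1)C2)c1cc(OCc5ccc(C)cc5)c(OCc5ccc(C)cc5)c(OCc5ccc(C)cc5)c1 | intermediate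
27 | analogue of 26 with a free 2-hydroxy group in place of 2-(TBSO) on the 2,4,6-trioxygenated phenyl ring | O=C(O[C@H](Cc1c(O)cc(OCc5ccc(C)cc5)cc1OCc5ccc(C)cc5)[C@H](c1cc(OCc5ccc(C)cc5)c(OCc5ccc(C)cc5)c(OCc5ccc(C)cc5)c1)c1c(OCc5ccc(C)cc5)cc(OCc5ccc(C)cc5)c2c1O[C@H](c1cc(OCc5ccc(C)cc5)c(OCc5ccc(C)cc5)c(OCc5ccc(C)cc5)c1)[C@H](OC(=O)c1cc(OCc5ccc(C)cc5)c(OCc5ccc(C)cc5)c(OCc5ccc(C)cc5)c1)C2)c1cc(OCc5ccc(C)cc5)c(OCc5ccc(C)cc5)c(OCc5ccc(C)cc5)c1 | intermediate
28 | (1R,2R)-1-[(2R,3R)-5,7-dihydroxy-3-[(3,4,5-trihydroxybenzoyl)oxy]-2-(3,4,5-trihydroxyphenyl)-3,4-dihydro-2H-chromen-8-yl]-1-(3,4,5-trihydroxyphenyl)-3-(2,4,6-trihydroxyphenyl)propan-2-yl 3,4,5-trihydroxybenzoate (CNP0155034.2) | O=C(O[C@H](Cc1c(O)cc(O)cc1O)[C@H](c1cc(O)c(O)c(O)c1)c1c(O)cc(O)c2c1O[C@H](c1cc(O)c(O)c(O)c1)[C@H](OC(=O)c1cc(O)c(O)c(O)c1)C2)c1cc(O)c(O)c(O)c1 | target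

**Totals**
Total step count: 14. Longest linear sequence: 12 steps (1, 3, 4, 5, 7, 8, 9, 10, 11, 12, 13, 14).

**Three steps most likely to fail**

Step 13 (the proposed new step). The aroyl triflate may C-acylate the electron-rich rings instead of the epoxide oxygen, the silyl ether oxygen may capture the cation, and C6 attack or self-condensation may compete. The fallback uses known chemistry and sets out from the isolated chloro ester 21 and the flavan 23 (3 equiv). AgOSO2CF3 and 2,6-di-tert-butyl-4-methylpyridine in CH2Cl2 at −78 → −30 °C abstract the benzylic chloride with anchimeric assistance of the vicinal ester (Koenigs–Knorr-type activation), which gives the same dioxolanylium triflate 25. Friedel–Crafts alkylation at C8 follows, the same acyloxonium-directed benzylation logic used for 4→8 flavan couplings, and no free acylating agent is ever present. It comes back to the route at 26 and makes no compound outside the list, F0.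

Step 12. Ionisation of the benzylic chloride with ester participation would give the 2,3-trans isomer, and E2 elimination is possible. The fallback sets out from the alkene 19. Epoxidation with the enantiomeric Shi ketone (from L-fructose, same conditions as step 10) gives (2S,3S)-2-[2-(TBSO)-4,6-bis(MBnO)benzyl]-3-[3,4,5-tris(MBnO)phenyl]oxirane F1. HF·pyridine in THF at 0 °C frees 3,5-bis(MBnO)-2-{[(2S,3S)-3-[3,4,5-tris(MBnO)phenyl]oxiran-2-yl]methyl}phenol F2, which closes under the same acidic conditions by 6-endo attack at the benzylic carbon with inversion to (2R,3S)-5,7-bis(MBnO)-2-[3,4,5-tris(MBnO)phenyl]-3,4-dihydro-2H-chromen-3-ol F3. Dess–Martin periodinane in CH2Cl2 gives (2R)-5,7-bis(MBnO)-2-[3,4,5-tris(MBnO)phenyl]-2H-chromen-3(4H)-one F4. LiBH(s-Bu)3 in THF at −78 °C delivers hydride anti to the 2-aryl group and gives (2R,3R)-5,7-bis(MBnO)-2-[3,4,5-tris(MBnO)phenyl]-3,4-dihydro-2H-chromen-3-ol F5. Esterification with 13 (Et3N, DMAP, CH2Cl2) comes back to the route at 23.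

Step 11. Chloride may return without full inversion, the electron-rich aryl epoxide may undergo Meinwald rearrangement to a ketone, or the silyl ether may capture the cation. The fallback sets out from the epoxide 20 and separates opening from acylation. Pyridinium chloride in CH2Cl2 at −30 °C opens the epoxide at the benzylic carbon with inversion to (1S,2R)-1-chloro-3-[2-(TBSO)-4,6-bis(MBnO)phenyl]-1-[3,4,5-tris(MBnO)phenyl]propan-2-ol F6. Acylation of the secondary alcohol with 13 (pyridine, DMAP cat., CH2Cl2, 0 °C) comes back to the route at 21.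

**Further compounds**
F0 | step 13 | none | none
F1 | step 12 | (2S,3S)-2-[2-(TBSO)-4,6-bis(MBnO)benzyl]-3-[3,4,5-tris(MBnO)phenyl]oxirane | CC(C)(C)[Si](C)(C)Oc1cc(OCc5ccc(C)cc5)cc(OCc5ccc(C)cc5)c1C[C@@H]3O[C@H]3c4cc(OCc5ccc(C)cc5)c(OCc5ccc(C)cc5)c(OCc5ccc(C)cc5)c4
F2 | step 12 | 3,5-bis(MBnO)-2-{[(2S,3S)-3-[3,4,5-tris(MBnO)phenyl]oxiran-2-yl]methyl}phenol | Oc1cc(OCc5ccc(C)cc5)cc(OCc5ccc(C)cc5)c1C[C@@H]3O[C@H]3c4cc(OCc5ccc(C)cc5)c(OCc5ccc(C)cc5)c(OCc5ccc(C)cc5)c4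
F3 | step 12 | (2R,3S)-5,7-bis(MBnO)-2-[3,4,5-tris(MBnO)phenyl]-3,4-dihydro-2H-chromen-3-ol | c1c(OCc5ccc(C)cc5)cc(OCc5ccc(C)cc5)c2c1O[C@H](c4cc(OCc5ccc(C)cc5)c(OCc5ccc(C)cc5)c(OCc5ccc(C)cc5)c4)[C@@H](O)C2
F4 | step 12 | (2R)-5,7-bis(MBnO)-2-[3,4,5-tris(MBnO)phenyl]-2H-chromen-3(4H)-one | c1c(OCc5ccc(C)cc5)cc(OCc5ccc(C)cc5)c2c1O[C@H](c4cc(OCc5ccc(C)cc5)c(OCc5ccc(C)cc5)c(OCc5ccc(C)cc5)c4)C(=O)C2
F5 | step 12 | (2R,3R)-5,7-bis(MBnO)-2-[3,4,5-tris(MBnO)phenyl]-3,4-dihydro-2H-chromen-3-ol | c1c(OCc5ccc(C)cc5)cc(OCc5ccc(C)cc5)c2c1O[C@H](c4cc(OCc5ccc(C)cc5)c(OCc5ccc(C)cc5)c(OCc5ccc(C)cc5)c4)[C@H](O)C2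
F6 | step 11 | (1S,2R)-1-chloro-3-[2-(TBSO)-4,6-bis(MBnO)phenyl]-1-[3,4,5-tris(MBnO)phenyl]propan-2-ol | CC(C)(C)[Si](C)(C)Oc1cc(OCc5ccc(C)cc5)cc(OCc5ccc(C)cc5)c1C[C@@H](O)[C@@H](Cl)c4cc(OCc5ccc(C)cc5)c(OCc5ccc(C)cc5)c(OCc5ccc(C)cc5)c4
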